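## Retrosynthetic overview

- Target ⇐ one-flask epoxidation of the C1=C6 bond of a cyclohexadiene triester, followed by opening of that oxirane at C1 with help from the neighbouring C2 acetate. This mirrors the epoxide-to-diol stage of the presumed biosynthesis.
- Diene triester ⇐ twofold dehydrobromination of a cyclohexene carrying the trans C2-O/C3-OBz pair ⇐ trans opening of an oxirane by benzoic acid, the counterpart of benzoate opening the arene oxide.
- Oxirane ⇐ enantioselective desymmetrising epoxidation of achiral (cyclohexa-2,5-dienyl)methanol ⇐ Birch reduction and LiAlH4 reduction of benzoic acid.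
- Ring order: the carbocycle is not built but taken from benzoic acid by dearomatisation. The first oxirane (C2–C3) is formed in step 3 and opened in step 4. The second oxirane (C1–C6) is formed in step 8 and opened in the same flask through a transient five-membered acetoxonium ring.

Assumption: biogenetic ring numbering is used (C1 carries CH2OBz and OH, C2 the acetate, C3 the benzoate, C4=C5 the alkene, C6 the secondary OH). The target SMILES then reads 1R,2S,3R,6S, with O1/O2 cis, O2/O3 trans, and O6 trans to O1 and cis to O3.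

## Route

Step 1
Reactants: 1 benzoic acid
Product: 2 cyclohexa-2,5-diene-1-carboxylic acid
Conditions: Na, EtOH, liq. NH3, −78 to −33 °C; then NH4Cl; aq. HCl
Reagents that add atoms: none
Why: Birch reduction, in which the carboxylate directs protonation to C1 and C4 so that only the unconjugated 2,5-diene forms (the classical preparation of 1,4-dihydrobenzoic acid); no stereocentre is created and the benzoate ring becomes the future cyclohexene core.

Step 2
Reactants: 2 cyclohexa-2,5-diene-1-carboxylic acid
Product: 3 (cyclohexa-2,5-dien-1-yl)methanol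
Conditions: LiAlH4, Et2O, 0 °C to rt; aqueous work-up
Reagents that add atoms: none
Why: Hydride reduction of a carboxylic acid by LiAlH4, which leaves isolated alkenes alone and does not isomerise the skipped diene under aprotic conditions; no stereocentre is created.

Step 3
Reactants: 3 (cyclohexa-2,5-dien-1-yl)methanol
Product: 4 ((1R,2S,6S)-7-oxabicyclo[4.1.0]hept-3-en-2-yl)methanol (oxirane cis to CH2OH)
Conditions: VO(OiPr)3 (2 mol %), (R,R)- or (S,S)-N,N'-dihydroxy-N,N'-bis(diphenylacetyl)cyclohexane-1,2-diamine (4 mol %; the enantiomer that gives 4, fixed in one screening run), cumene hydroperoxide (1.0 equiv), toluene, 0 °C to rt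
Reagents that add atoms: cumene hydroperoxide, CC(C)(OO)c1ccccc1
Why: Proposed new method: the homoallylic CH2OH binds the chiral vanadium hydroxamate peroxide and delivers oxygen intramolecularly to one of the two enantiotopic ring alkenes on the face cis to CH2OH, so C1, C2 and C3 are set in one event, and faster second epoxidation of the minor enantiomer should raise the ee; the closest known reaction types are the catalytic asymmetric epoxidation of homoallylic alcohols with vanadium bis-hydroxamic acid catalysts and the syn-selective VO(acac)2/t-BuOOH epoxidation of cyclohex-2-enylmethanols, and this oxirane stands in for the arene oxide of the biosynthesis.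

Step 4
Reactants: 4 ((1R,2S,6S)-7-oxabicyclo[4.1.0]hept-3-en-2-yl)methanol; 1 benzoic acid (1.5 equiv)
Product: 5 (1R,5S,6R)-6-hydroxy-5-(hydroxymethyl)cyclohex-3-en-1-yl benzoate
Conditions: n-Bu4N+ PhCO2− (10 mol %), MeCN, 70 °C
Reagents that add atoms: none
Why: Carboxylate-catalysed acid–epoxide addition (SN2), in which benzoate attacks anti to the oxirane oxygen at C3, the carbon remote from the C1 substituent, as is usual for cis-3-substituted cyclohexene oxides; C3 is inverted and C2 untouched, giving the trans C2-OH/C3-OBz pattern.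

Step 5
Reactants: 5 (1R,5S,6R)-6-hydroxy-5-(hydroxymethyl)cyclohex-3-en-1-yl benzoate
Product: 7 (1R,5S,6R)-6-acetoxy-5-[(benzoyloxy)methyl]cyclohex-3-en-1-yl benzoate, via hydroxy dibenzoate 6 (not isolated)
Conditions: BzCl (1.05 equiv), pyridine, CH2Cl2, −30 °C; then Ac2O (3 equiv), DMAP (10 mol %), rt
Reagents that add atoms: benzoyl chloride, O=C(Cl)c1ccccc1; acetic anhydride, CC(=O)OC(C)=O
Why: Sequential acylation, in which benzoyl chloride at low temperature esterifies only the primary hydroxyl and the hindered secondary C2 hydroxyl is then acetylated under DMAP catalysis; no stereocentre is touched.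

Step 6
Reactants: 7 (1R,5S,6R)-6-acetoxy-5-[(benzoyloxy)methyl]cyclohex-3-en-1-yl benzoate
Product: 8 (1R,2R,3S,4R,5R)-2-acetoxy-3-[(benzoyloxy)methyl]-4,5-dibromocyclohexyl benzoate
Conditions: Br2 (1.05 equiv), CH2Cl2, −78 °C
Reagents that add atoms: bromine, BrBr
Why: Electrophilic anti addition of bromine to the only remaining alkene, through a bromonium ion formed on the face opposite the C1 substituent and opened by bromide at the less hindered C5; this gives the trans-dibromide, whose two new stereocentres are only transient.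

Step 7
Reactants: 8 (1R,2R,3S,4R,5R)-2-acetoxy-3-[(benzoyloxy)methyl]-4,5-dibromocyclohexyl benzoate
Product: 11 (1R,6R)-6-acetoxy-5-[(benzoyloxy)methyl]cyclohexa-2,4-dien-1-yl benzoate, via allylic bromide 9 (not isolated), via allylic chloride 10 (not isolated)
Conditions: LiCl (5 equiv), Li2CO3 (3 equiv), HMPA, 90 °C
Reagents that add atoms: none
Why: Twofold dehydrohalogenation (E2), in which anti loss of H4/Br5 gives allylic bromide 9, chloride then inverts C6 by SN2 because H1 is cis to the C6 bromide, and anti loss of H1/Cl from 10 gives the conjugated diene; C2 and C3 are untouched, and the precedent is the conversion of trans-diacyloxy-dibromocyclohexanes into trans-5,6-diacyloxycyclohexa-1,3-dienes under these conditions.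

Step 8
Reactants: 11 (1R,6R)-6-acetoxy-5-[(benzoyloxy)methyl]cyclohexa-2,4-dien-1-yl benzoate
Product: 14 HY-N2634 [(1R,2S,5R,6S)-6-acetoxy-5-(benzoyloxy)-1,2-dihydroxycyclohex-3-en-1-yl]methyl benzoate, via anti-epoxide 12 (not isolated), via acetoxonium ion 13 (not isolated)
Conditions: DMDO (1.1 equiv), acetone/CH2Cl2, −20 to 0 °C; then H2O, HClO4 (10 mol %), 0 °C to rt
Reagents that add atoms: dimethyldioxirane, CC1(C)OO1; water, O
Why: Dioxirane epoxidation of the more substituted C1=C6 bond from the face opposite the pseudo-axial C2 acetate gives 12, which sets C6–O; the trans C2 acetate then opens the protonated oxirane at C1 with inversion (epoxy ester to acyloxonium rearrangement, neighbouring-group participation) to give 13, and water collapses 13 to the cis C1-OH/C2-OAc pair, the secondary acetate being favoured over the tertiary one.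

## Compound list

1 | benzoic acid | O=C(O)c1ccccc1 | starting material
2 | cyclohexa-2,5-diene-1-carboxylic acid | O=C(O)C1C=CCC=C1 | intermediate
3 | (cyclohexa-2,5-dien-1-yl)methanol | OCC1C=CCC=C1 | intermediate
4 | ((1R,2S,6S)-7-oxabicyclo[4.1.0]hept-3-en-2-yl)methanol | OC[C@@H]1C=CC[C@@H]2O[C@H]12 | intermediate
5 | (1R,5S,6R)-6-hydroxy-5-(hydroxymethyl)cyclohex-3-en-1-yl benzoate | OC[C@@H]1C=CC[C@@H](OC(=O)c2ccccc2)[C@@H]1O | intermediate
6 | (1R,5S,6R)-5-[(benzoyloxy)methyl]-6-hydroxycyclohex-3-en-1-yl benzoate | O=C(c1ccccc1)OC[C@@H]1C=CC[C@@H](OC(=O)c2ccccc2)[C@@H]1O | intermediate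
7 | (1R,5S,6R)-6-acetoxy-5-[(benzoyloxy)methyl]cyclohex-3-en-1-yl benzoate | O=C(c1ccccc1)OC[C@@H]1C=CC[C@@H](OC(=O)c2ccccc2)[C@@H]1OC(C)=O | intermediate
8 | (1R,2R,3S,4R,5R)-2-acetoxy-3-[(benzoyloxy)methyl]-4,5-dibromocyclohexyl benzoate | O=C(c1ccccc1)OC[C@@H]1[C@@H](Br)[C@H](Br)C[C@@H](OC(=O)c2ccccc2)[C@@H]1OC(C)=O | intermediate
9 | (1R,4S,5S,6R)-6-acetoxy-5-[(benzoyloxy)methyl]-4-bromocyclohex-2-en-1-yl benzoate | O=C(c1ccccc1)OC[C@@H]1[C@@H](Br)C=C[C@@H](OC(=O)c2ccccc2)[C@@H]1OC(C)=O | intermediate
10 | (1R,4R,5S,6R)-6-acetoxy-5-[(benzoyloxy)methyl]-4-chlorocyclohex-2-en-1-yl benzoate | O=C(c1ccccc1)OC[C@@H]1[C@H](Cl)C=C[C@@H](OC(=O)c2ccccc2)[C@@H]1OC(C)=O | intermediate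
11 | (1R,6R)-6-acetoxy-5-[(benzoyloxy)methyl]cyclohexa-2,4-dien-1-yl benzoate | O=C(c1ccccc1)OCC1=CC=C[C@@H](OC(=O)c2ccccc2)[C@@H]1OC(C)=O | intermediate
12 | (1S,4R,5S,6S)-5-acetoxy-6-[(benzoyloxy)methyl]-7-oxabicyclo[4.1.0]hept-2-en-4-yl benzoate (oxirane trans to the C2 acetate) | O=C(c1ccccc1)OC[C@]12O[C@H]1C=C[C@@H](OC(=O)c1ccccc1)[C@@H]2OC(C)=O | intermediate
13 | cis-fused 2-methyl-1,3-dioxolan-2-ylium (acetoxonium) ion bridging O1 and O2, C6-OH and C3-OBz on the opposite face, all ring stereocentres as in 14 | C[C+]1O[C@H]2[C@H](OC(=O)c3ccccc3)C=C[C@H](O)[C@@]2(COC(=O)c2ccccc2)O1 | intermediate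
14 | HY-N2634, [(1R,2S,5R,6S)-6-acetoxy-5-(benzoyloxy)-1,2-dihydroxycyclohex-3-en-1-yl]methyl benzoate | CC(=O)O[C@H]1[C@H](OC(=O)c2ccccc2)C=C[C@H](O)[C@]1(O)COC(=O)c1ccccc1 | target

## Step count and risks

Total step count: 8. Longest linear sequence: 8 (benzoic acid to 14).

The three steps most likely to fail are steps 3, 7 and 8.

**Step 3.** The desymmetrising epoxidation is untested on this diene, over-oxidation to a bis-epoxide costs yield, and the ee is unknown. The fallback sets out from 3. Epoxidation with VO(acac)2 and t-BuOOH, without a chiral ligand but still syn-selective, gives 4 together with its mirror image ((1S,2R,6R)-7-oxabicyclo[4.1.0]hept-3-en-2-yl)methanol F1. Enantioselection is then moved into the ring opening as a kinetic resolution. Benzoic acid 1 (0.5 equiv), i-Pr2NEt and the enantiopure benzoate of trivalent cobalt with N,N'-bis(3,5-di-tert-butylsalicylidene)cyclohexane-1,2-diamine (C43H57CoN2O4, the enantiomer matched to 4) in t-BuOMe open only 4. Unreacted F1 is separated and the route is rejoined at 5.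

**Step 7.** The C6 bromide of 8 is cis to H1, so the second elimination depends on halide-exchange epimerisation, and the product can aromatise by loss of a carboxylic acid. The fallback sets out from 7 and uses a selenoxide syn-elimination, which suits the cis H1. PhSeCl in CH2Cl2 at −78 °C adds anti across C5=C6 with selenium on the face opposite CH2OBz, giving (1R,2R,3S,4R,5R)-2-acetoxy-3-[(benzoyloxy)methyl]-5-chloro-4-(phenylselanyl)cyclohexyl benzoate F2. H2O2 and pyridine oxidise it, and the selenoxide eliminates towards H1 to give (1R,2R,5R)-2-acetoxy-3-[(benzoyloxy)methyl]-5-chlorocyclohex-3-en-1-yl benzoate F3. DBU then removes H4 and chloride in an anti E2 and the route is rejoined at 11.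

**Step 8.** Facial selectivity of the epoxidation may be low, and water attack at the allylic C6 or SN2' attack at C4 may compete with the acetate-assisted opening at C1. The fallback sets out from 6, isolated by stopping step 5 after the benzoylation, and uses hydroxyl-directed epoxidation on the other face followed by hydrolysis at C6.
- Bromination as in step 6 gives (1R,2R,3S,4R,5R)-3-[(benzoyloxy)methyl]-4,5-dibromo-2-hydroxycyclohexyl benzoate F4.
- Dehydrobromination as in step 7 gives (1R,6R)-5-[(benzoyloxy)methyl]-6-hydroxycyclohexa-2,4-dien-1-yl benzoate F5.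
- VO(acac)2 and t-BuOOH deliver oxygen cis to the free C2 hydroxyl, giving (1R,4R,5S,6S)-6-[(benzoyloxy)methyl]-5-hydroxy-7-oxabicyclo[4.1.0]hept-2-en-4-yl benzoate F6.
- Ac2O, pyridine and DMAP give (1R,4R,5S,6R)-5-acetoxy-6-[(benzoyloxy)methyl]-7-oxabicyclo[4.1.0]hept-2-en-4-yl benzoate F7.
- Dilute HClO4 in aqueous THF opens this vinyl oxirane at the allylic C6 with inversion, and the route is rejoined at 14.

Further compounds
F1 | step 3 | ((1S,2R,6R)-7-oxabicyclo[4.1.0]hept-3-en-2-yl)methanol | OC[C@H]1C=CC[C@H]2O[C@@H]12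
F2 | step 7 | (1R,2R,3S,4R,5R)-2-acetoxy-3-[(benzoyloxy)methyl]-5-chloro-4-(phenylselanyl)cyclohexyl benzoate | O=C(c1ccccc1)OC[C@@H]1[C@@H]([Se]c2ccccc2)[C@H](Cl)C[C@@H](OC(=O)c2ccccc2)[C@@H]1OC(C)=O
F3 | step 7 | (1R,2R,5R)-2-acetoxy-3-[(benzoyloxy)methyl]-5-chlorocyclohex-3-en-1-yl benzoate | O=C(c1ccccc1)OCC1=C[C@H](Cl)C[C@@H](OC(=O)c2ccccc2)[C@@H]1OC(C)=O
F4 | step 8 | (1R,2R,3S,4R,5R)-3-[(benzoyloxy)methyl]-4,5-dibromo-2-hydroxycyclohexyl benzoate | O=C(c1ccccc1)OC[C@@H]1[C@@H](Br)[C@H](Br)C[C@@H](OC(=O)c2ccccc2)[C@@H]1O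
F5 | step 8 | (1R,6R)-5-[(benzoyloxy)methyl]-6-hydroxycyclohexa-2,4-dien-1-yl benzoate | O=C(c1ccccc1)OCC1=CC=C[C@@H](OC(=O)c2ccccc2)[C@@H]1O
F6 | step 8 | (1R,4R,5S,6S)-6-[(benzoyloxy)methyl]-5-hydroxy-7-oxabicyclo[4.1.0]hept-2-en-4-yl benzoate | O=C(c1ccccc1)OC[C@@]12O[C@@H]1C=C[C@@H](OC(=O)c1ccccc1)[C@@H]2O
F7 | step 8 | (1R,4R,5S,6R)-5-acetoxy-6-[(benzoyloxy)methyl]-7-oxabicyclo[4.1.0]hept-2-en-4-yl benzoate | O=C(c1ccccc1)OC[C@@]12O[C@@H]1C=C[C@@H](OC(=O)c1ccccc1)[C@@H]2OC(C)=O
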